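Elm is the run to read, since east has elm's charges carried on to 40 min, and south-east, south and west have the same charges with one of them let in late.

in all of them: free catalyst 0.50 mM
- elm: substrate 0.050 M; reagent 0.075 M; second catalyst 0.27 mM; run made earlier
- ash: substrate 0.050 M; reagent 0.075 M; second catalyst 0.14 mM; run made earlier
- birch: substrate 0.050 M; reagent 0.075 M; second catalyst 0.20 mM; run made earlier
- south-east: substrate 0.050 M (fed, over 30 min); reagent 0.0750 M; second catalyst 0.27 mM; all else is in the flask from the start; the feed brings no volume worth counting; time 40 min
- east: substrate 0.050 M; reagent 0.0750 M; second catalyst 0.27 mM; everything together at the start; time 40 min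
- south: substrate 0.050 M (in portions, 5, over 30 min); reagent 0.0750 M; second catalyst 0.27 mM; first portion at the start, last at 30 min; time 40 min
- west: substrate 0.050 M; reagent 0.0750 M (fed, over 30 min); second catalyst 0.27 mM; all else is in the flask from the start; the feed brings no volume worth counting; time 40 min

- elm (time / min: product / %): 2.00: 12.6; 4.00: 23.9; 6.00: 34.1; 12.0: 57.1; 25.0: 83.6
- ash (time / min: product / %): 2.50: 8.5; 5.00: 16.6; 10.0: 30.1; 15.0: 42.1; 30.0: 67.2
- birch (time / min: product / %): 6.00: 26.6; 12.0: 46.1; 20.0: 65.8; 25.0: 73.6; 30.0: 79.7

(readings scatter by 0.5 percentage points)



* the flask that comes out highest in amount of product, in percent of the substrate charged, or "all alike" when all lie within 1.5 percentage points (south-east / east / south / west / all alike)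
* product at the end, in percent of the substrate charged, south-east
* product at the end, in percent of the substrate charged, east
* product at the end, in percent of the substrate charged, south
* product at the end, in percent of the substrate charged, west

Elm looks odd at first. Taking one reagent per product, reagent has fallen to 44.3% of its charge by 25.0 min. Yet the slope of the log of u, the fraction of the substrate charge not yet product, rises from 0.0673 min⁻¹ at the start to 0.0740 min⁻¹ between 12.0 min and 25.0 min, near enough a pseudo-first-order line as read.

The two go together. In units of the substrate charge, reagent stands at u plus a fixed excess e of 0.500. Let the rate be proportional to reagent times a share u/(u+e) of busy second catalyst: the reagent cancels the denominator, and what remains is proportional to u. So the nearly straight line does not speak against first order in reagent, and we take first order.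

A late charge is then a correction to elm's clock. We call the feed delay, the mean time by which a parcel of the charge arrives after the start, 15.0 min; the equal portions of south arrive with the same mean. As a first estimate, we expect south-east, south and west at 40 min to stand where elm stood at 25.0 min, the reading 83.6%. East has no delay: elm's mean slope to that reading, 0.0723 min⁻¹, gives 94.5%, so we put east on top.

The forecast gives 81% for south-east, 94.5% for east, 79% for south and 93.5% for west, also with east on top, on the ground “I take reagent as zero order”, which puts it 9.9 percentage points above our reckoning on west.

East comes out highest at 94.8%, with south-east at 84.5%, south at 82.9% and west at 81.8%.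

    reagent + catalyst intermediate → second catalyst + product (k = 4.20 M⁻¹ s⁻¹)
    second catalyst + open intermediate ⇌ catalyst intermediate (K = 65.0 M⁻¹, k = 1100 M⁻¹ s⁻¹)
    substrate + free catalyst ⇌ free catalyst + open intermediate (K = 2.50, k = 280 M⁻¹ s⁻¹)

West ends 1.8 points below elm's reading at the delayed time. With the dosing of west cut to 3.00 min, the delay is 1.50 min, elm's slope gives 93.8%, and that flask gives 94.2%. In east, the path from substrate and free catalyst to open intermediate has half its turnover up to 40 min done by 0.0995 min, while the path from second catalyst and open intermediate to catalyst intermediate needs 8.96 min. At 20.0 min, east holds 16.6% as open intermediate beside 6.72% as substrate.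

All runs are simulated from invented constants, noise included.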